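**Retrosynthetic overview**

- The strategy rests on one feature: the ester carbon on ring A C1 and the hydroxymethyl carbon on ring B C2' both sit ortho to the diaryl ether oxygen (C2–O–C1'). Joined as C(=O)–O–CH2 they form the lactone of an eight-membered dibenzo[b,g][1,5]dioxocin-5-one, so the target comes from methanolysis of that lactone.
- The prenyl group on ring A C5 comes from an aromatic Claisen rearrangement of the 1,1-dimethylallyl ether of the ring A phenol, made by propargylation and semihydrogenation.
- The lactone is closed at the O–C1' bond by intramolecular Ullmann etherification of a 2-bromobenzyl 2,6-dihydroxybenzoate, while ring A is still symmetrical.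
- The bromo ester comes from carboxylate alkylation of 2,6-dihydroxy-4-methylbenzoic acid with 2-bromo-3,5-dimethoxybenzyl bromide (from 3,5-dimethoxybenzyl alcohol).
- Ring order: rings A and B are bought; the only ring formed is the temporary eight-membered lactone (step 4), opened again in step 8.

Key step: step 4

Remark: the target has no stereocentre and no configured double bond. Tricyclic intermediates are numbered as dibenzo[b,g][1,5]dioxocin (C5 lactone carbonyl, O6, C7 benzylic CH2, O12 diaryl ether oxygen; ring A = C1–C4, ring B = C8–C11).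

**Route**

Step 1
Reactants: 1 3,5-dimethoxybenzyl alcohol
Product: 2 (2-bromo-3,5-dimethoxyphenyl)methanol
Conditions: NBS (1.0 equiv), MeCN, 0 °C to rt, dark
Reagents that add atoms: N-bromosuccinimide, O=C1CCC(=O)N1Br
Why: Electrophilic aromatic bromination, in which C2 (ortho to one methoxy group, para to the other) is the usual site of monobromination in 3,5-dimethoxybenzyl systems and the position between the two methoxy groups is the less reactive one.

Step 2
Reactants: 2 (2-bromo-3,5-dimethoxyphenyl)methanol
Product: 3 2-bromo-1-(bromomethyl)-3,5-dimethoxybenzene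
Conditions: PBr3 (0.4 equiv), CH2Cl2, 0 °C
Reagents that add atoms: phosphorus tribromide, BrP(Br)Br
Why: Conversion of a benzylic alcohol into the bromide through its phosphite ester and SN2 displacement by bromide, which leaves the aryl bromide and the methyl ethers untouched.

Step 3
Reactants: 3 2-bromo-1-(bromomethyl)-3,5-dimethoxybenzene; 4 2,6-dihydroxy-4-methylbenzoic acid
Product: 5 (2-bromo-3,5-dimethoxyphenyl)methyl 2,6-dihydroxy-4-methylbenzoate
Conditions: KHCO3 (1.1 equiv), DMF, rt
Reagents that add atoms: none
Why: Carboxylate O-alkylation (SN2), in which hydrogencarbonate deprotonates only the strongly acidic carboxyl group while both phenols stay protonated and hydrogen-bonded to the carbonyl, and room temperature avoids decarboxylation of the 2,6-dihydroxybenzoic acid.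

Step 4
Reactants: 5 (2-bromo-3,5-dimethoxyphenyl)methyl 2,6-dihydroxy-4-methylbenzoate
Product: 6 4-hydroxy-9,11-dimethoxy-2-methyl-5H,7H-dibenzo[b,g][1,5]dioxocin-5-one
Conditions: CuI (30 mol%), N,N-dimethylglycine (60 mol%), Cs2CO3 (3 equiv), 4 Å MS, 1,4-dioxane, 100 °C, Ar, syringe-pump addition of 5 to 0.005 M
Reagents that add atoms: none
Why: Intramolecular Ullmann diaryl ether synthesis: the cesium phenoxide of ring A binds the dimethylglycinate-ligated monovalent copper, the tethered C1'–Br bond of ring B adds oxidatively to give a nine-membered aryl(phenoxido) trivalent copper chelate, and C–O reductive elimination forms the O–C1' bond and returns monovalent copper. The closest known reaction type is the copper/amino acid-catalysed Ullmann etherification in its ring-closing form, as used for medium and large diaryl ether rings. The one ring formed, the eight-membered 1,5-dioxocin-5-one, is closed by O-arylation at the sp2 carbon C1', with the three-atom C(=O)–O–CH2 tether holding phenoxide and bromide ortho to its two ends. No stereocentre is created. The step needs cyclisation to win over intermolecular coupling, which syringe-pump addition to 0.005 M should secure, while site selectivity on ring A is no issue because its two phenols are equivalent by symmetry. The benzylic ester should survive because the medium is anhydrous and Cs2CO3 is not nucleophilic.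

Step 5
Reactants: 6 4-hydroxy-9,11-dimethoxy-2-methyl-5H,7H-dibenzo[b,g][1,5]dioxocin-5-one; 7 3-chloro-3-methylbut-1-yne
Product: 8 9,11-dimethoxy-2-methyl-4-[(2-methylbut-3-yn-2-yl)oxy]-5H,7H-dibenzo[b,g][1,5]dioxocin-5-one
Conditions: DBU (1.5 equiv), CuCl2·2H2O (1 mol%), MeCN, 0 °C to rt
Reagents that add atoms: none
Why: Copper-catalysed propargylic etherification of a phenol with a tertiary propargyl chloride, in which DBU gives the phenoxide and the copper acetylide of 7 ionises to a copper allenylidene that is captured at the tertiary carbon, so the only free hydroxyl of 6 becomes the 1,1-dimethylpropargyl ether without opening the lactone.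

Step 6
Reactants: 8 9,11-dimethoxy-2-methyl-4-[(2-methylbut-3-yn-2-yl)oxy]-5H,7H-dibenzo[b,g][1,5]dioxocin-5-one
Product: 9 9,11-dimethoxy-2-methyl-4-[(2-methylbut-3-en-2-yl)oxy]-5H,7H-dibenzo[b,g][1,5]dioxocin-5-one
Conditions: H2 (1 atm), Pd/CaCO3 poisoned with Pb(OAc)2 (Lindlar catalyst), quinoline, EtOAc, rt, stopped after 1 equiv H2
Reagents that add atoms: none
Why: Lindlar semihydrogenation of the terminal alkyne to the vinyl group, on a poisoned catalyst that should not hydrogenolyse the benzylic lactone C–O bond or reduce the arenes.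

Step 7
Reactants: 9 9,11-dimethoxy-2-methyl-4-[(2-methylbut-3-en-2-yl)oxy]-5H,7H-dibenzo[b,g][1,5]dioxocin-5-one
Product: 11 4-hydroxy-9,11-dimethoxy-2-methyl-3-(3-methylbut-2-en-1-yl)-5H,7H-dibenzo[b,g][1,5]dioxocin-5-one, via cyclohexa-2,4-dienone 10 (not isolated)
Conditions: N,N-diethylaniline, 120 °C, Ar
Reagents that add atoms: none
Why: Aromatic Claisen rearrangement ([3,3]-sigmatropic shift with allyl inversion), which turns the 1,1-dimethylallyl ether into a 3-methylbut-2-enyl group on C3, the only ortho position that can rearomatise (the other, C4a, carries the lactone carbonyl), with dienone 10 tautomerising to the phenol and the basic solvent suppressing loss of isoprene.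

Step 8
Reactants: 11 4-hydroxy-9,11-dimethoxy-2-methyl-3-(3-methylbut-2-en-1-yl)-5H,7H-dibenzo[b,g][1,5]dioxocin-5-one
Product: 12 methyl 2-hydroxy-6-[2-(hydroxymethyl)-4,6-dimethoxyphenoxy]-4-methyl-3-(3-methylbut-2-en-1-yl)benzoate
Conditions: K2CO3 (0.5 equiv), MeOH, rt to 40 °C; then aq. NH4Cl
Reagents that add atoms: methanol, CO
Why: Base-mediated transesterification (methanolysis) of the strained eight-membered benzylic lactone by acyl–oxygen cleavage, which releases the ring A methyl ester and the ring B hydroxymethyl group together, driven by ring-strain relief and the excess of methanol, with a non-acidic work-up so that the ortho-prenyl phenol is not cyclised to a chroman.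

**Compound list**

1 | 3,5-dimethoxybenzyl alcohol | COc1cc(CO)cc(OC)c1 | starting material
2 | (2-bromo-3,5-dimethoxyphenyl)methanol | COc1cc(CO)c(Br)c(OC)c1 | intermediate
3 | 2-bromo-1-(bromomethyl)-3,5-dimethoxybenzene | COc1cc(CBr)c(Br)c(OC)c1 | intermediate
4 | 2,6-dihydroxy-4-methylbenzoic acid | Cc1cc(O)c(C(=O)O)c(O)c1 | starting material
5 | (2-bromo-3,5-dimethoxyphenyl)methyl 2,6-dihydroxy-4-methylbenzoate | Cc1cc(O)c(C(=O)OCc2cc(OC)cc(OC)c2Br)c(O)c1 | intermediate
6 | 4-hydroxy-9,11-dimethoxy-2-methyl-5H,7H-dibenzo[b,g][1,5]dioxocin-5-one | Cc1cc(O)c2C(=O)OCc3cc(OC)cc(OC)c3Oc2c1 | intermediate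
7 | 3-chloro-3-methylbut-1-yne | CC(C)(Cl)C#C | starting material
8 | 9,11-dimethoxy-2-methyl-4-[(2-methylbut-3-yn-2-yl)oxy]-5H,7H-dibenzo[b,g][1,5]dioxocin-5-one | Cc1cc(OC(C)(C)C#C)c2C(=O)OCc3cc(OC)cc(OC)c3Oc2c1 | intermediate
9 | 9,11-dimethoxy-2-methyl-4-[(2-methylbut-3-en-2-yl)oxy]-5H,7H-dibenzo[b,g][1,5]dioxocin-5-one | Cc1cc(OC(C)(C)C=C)c2C(=O)OCc3cc(OC)cc(OC)c3Oc2c1 | intermediate
10 | 9,11-dimethoxy-2-methyl-3-(3-methylbut-2-en-1-yl)-3H,7H-dibenzo[b,g][1,5]dioxocine-4,5-dione (racemic at C3, not isolated) | CC1=CC2=C(C(=O)C1CC=C(C)C)C(=O)OCc3cc(OC)cc(OC)c3O2 | intermediate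
11 | 4-hydroxy-9,11-dimethoxy-2-methyl-3-(3-methylbut-2-en-1-yl)-5H,7H-dibenzo[b,g][1,5]dioxocin-5-one | Cc1cc2Oc3c(OC)cc(OC)cc3COC(=O)c2c(O)c1CC=C(C)C | intermediate
12 | methyl 2-hydroxy-6-[2-(hydroxymethyl)-4,6-dimethoxyphenoxy]-4-methyl-3-(3-methylbut-2-en-1-yl)benzoate | COC(=O)c1c(Oc2c(CO)cc(OC)cc2OC)cc(C)c(CC=C(C)C)c1O | target

**Step count**

Total steps: 8. Longest linear sequence: 8 steps (1 to 12).

**Steps most likely to fail**

1. Step 4.
 - What may go wrong: oxidative addition at the electron-rich C1'–Br bond, flanked on both sides, may be slow. Protodebromination, intermolecular etherification to oligomers, or phenoxide attack at the benzylic ester carbon could then outrun the closure. The ester must also twist into the cisoid geometry that the medium ring demands.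
 - Fallback: the tether is given up and the ether bond is made between two molecules with an aldehyde-activated bromide. It sets out from 2 and 4 and comes back to the route at 12.
 - Oxidation of 2 with MnO2 in CH2Cl2 should give 2-bromo-3,5-dimethoxybenzaldehyde F1. Esterification of 4 with MeI and KHCO3 in DMF should give methyl 2,6-dihydroxy-4-methylbenzoate F2.
 - Ullmann coupling of F1 with an excess of the symmetrical F2 (CuI, N,N-dimethylglycine, Cs2CO3, dioxane, 100 °C; the ortho formyl group assists the coupling) should give methyl 2-(2-formyl-4,6-dimethoxyphenoxy)-6-hydroxy-4-methylbenzoate F3.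
 - NaBH4 in MeOH at 0 °C reduces only the aldehyde, giving methyl 2-hydroxy-6-[2-(hydroxymethyl)-4,6-dimethoxyphenoxy]-4-methylbenzoate F4.
 - The operations of steps 5 to 7 are then applied to F4. Phenol-selective etherification with 7 (DBU, CuCl2·2H2O, MeCN) gives methyl 2-[2-(hydroxymethyl)-4,6-dimethoxyphenoxy]-4-methyl-6-[(2-methylbut-3-yn-2-yl)oxy]benzoate F5. Lindlar semihydrogenation gives methyl 2-[2-(hydroxymethyl)-4,6-dimethoxyphenoxy]-4-methyl-6-[(2-methylbut-3-en-2-yl)oxy]benzoate F6. Heating in N,N-diethylaniline rearranges F6 through methyl 2-[2-(hydroxymethyl)-4,6-dimethoxyphenoxy]-4-methyl-5-(3-methylbut-2-en-1-yl)-6-oxocyclohexa-1,3-diene-1-carboxylate F7 (not isolated) to 12.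

2. Step 5.
 - What may go wrong: O-alkylation may be sluggish because the phenol is hydrogen-bonded to, and shielded by, the lactone carbonyl. The tertiary chloride would then be consumed by elimination and alkyne self-coupling.
 - Fallback: the reverse-prenyl ether is made directly by Tsuji–Trost allylation. It sets out from 6 and comes back at 9, bypassing 8 and step 6.
 - 2-Methylbut-3-en-2-ol is converted (n-BuLi, then Boc2O, THF, 0 °C) into tert-butyl 2-methylbut-3-en-2-yl carbonate F8. Treatment of 6 with F8 and Pd(PPh3)4 (zerovalent palladium) in THF at 0 °C should give 9, with the phenoxide attacking the π-allyl complex at its tertiary terminus.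

3. Step 8.
 - What may go wrong: acyl substitution may be slow or incomplete, because the carbonyl is flanked by two ortho substituents and deactivated by the neighbouring phenoxide. The transesterification is also reversible.
 - Fallback: irreversible saponification followed by esterification through carboxylate alkylation, which does not depend on access to the carbonyl carbon. It sets out from 11 and comes back at 12.
 - LiOH in THF/H2O at 50 °C should open the lactone to 2-hydroxy-6-[2-(hydroxymethyl)-4,6-dimethoxyphenoxy]-4-methyl-3-(3-methylbut-2-en-1-yl)benzoic acid F9. MeI and KHCO3 in DMF at rt, with the same chemoselectivity as step 3, then methylate only the carboxylate to give 12.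

**Further compounds**

F1 | step 4 | 2-bromo-3,5-dimethoxybenzaldehyde | COc1cc(C=O)c(Br)c(OC)c1
F2 | step 4 | methyl 2,6-dihydroxy-4-methylbenzoate | COC(=O)c1c(O)cc(C)cc1O
F3 | step 4 | methyl 2-(2-formyl-4,6-dimethoxyphenoxy)-6-hydroxy-4-methylbenzoate | COC(=O)c1c(O)cc(C)cc1Oc1c(C=O)cc(OC)cc1OC
F4 | step 4 | methyl 2-hydroxy-6-[2-(hydroxymethyl)-4,6-dimethoxyphenoxy]-4-methylbenzoate | COC(=O)c1c(O)cc(C)cc1Oc1c(CO)cc(OC)cc1OC
F5 | step 4 | methyl 2-[2-(hydroxymethyl)-4,6-dimethoxyphenoxy]-4-methyl-6-[(2-methylbut-3-yn-2-yl)oxy]benzoate | COC(=O)c1c(OC(C)(C)C#C)cc(C)cc1Oc1c(CO)cc(OC)cc1OC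
F6 | step 4 | methyl 2-[2-(hydroxymethyl)-4,6-dimethoxyphenoxy]-4-methyl-6-[(2-methylbut-3-en-2-yl)oxy]benzoate | COC(=O)c1c(OC(C)(C)C=C)cc(C)cc1Oc1c(CO)cc(OC)cc1OC
F7 | step 4 | methyl 2-[2-(hydroxymethyl)-4,6-dimethoxyphenoxy]-4-methyl-5-(3-methylbut-2-en-1-yl)-6-oxocyclohexa-1,3-diene-1-carboxylate | COC(=O)C1=C(Oc2c(CO)cc(OC)cc2OC)C=C(C)C(CC=C(C)C)C1=O
F8 | step 5 | tert-butyl 2-methylbut-3-en-2-yl carbonate | CC(C)(C)OC(=O)OC(C)(C)C=C
F9 | step 8 | 2-hydroxy-6-[2-(hydroxymethyl)-4,6-dimethoxyphenoxy]-4-methyl-3-(3-methylbut-2-en-1-yl)benzoic acid | OC(=O)c1c(Oc2c(CO)cc(OC)cc2OC)cc(C)c(CC=C(C)C)c1O
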